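## Retrosynthetic overview

- Side-chain atoms are labelled C1' (OCH2) to C8' (lactone C=O); the coumarin is bought as umbelliferone.
- γ-Lactone (last ring): C6'–C7' bond by opening the terminal oxirane of a bis-epoxide with the lithium enolate of the (S)-lactic acid/pivalaldehyde acetal; the freed alkoxide closes the lactone.
- Both oxiranes (key step, one flask): hydroxyl-directed vanadium epoxidation of a (Z)-homoallylic chlorohydrin sets C2'/C3' 1,3-syn to C5'–O, then base closes the chlorohydrin.
- Aryl ether by Mitsunobu reaction with umbelliferone; the (Z)-olefin and C5' come from a dihydropyranone built from ethyl propiolate, (S)-epichlorohydrin and Me2CuLi.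
- Ring order: temporary dihydropyranone (opened again) → two oxiranes together → γ-lactone.

Assumption: the target is taken exactly as drawn in the SMILES, i.e. a (2'S,3'R) oxirane with the CH2OAr and CH2-lactone arms cis (Z-olefin derived) and a (2R,4R) lactone.

## Route

Step 1
Reactants: 1 ethyl propiolate; 2 (S)-epichlorohydrin
Product: 3 ethyl (5S)-6-chloro-5-hydroxyhex-2-ynoate
Conditions: n-BuLi, THF, −78 °C; BF3·OEt2; then 2, −78 °C; aq NH4Cl
Reagents that add atoms: none
Why: Yamaguchi–Hirao alkynylation: the BF3-activated epoxide is opened at its unsubstituted carbon by the lithium acetylide, so the C–O stereocentre of 2 is carried over unchanged as (5S).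

Step 2
Reactants: 3 ethyl (5S)-6-chloro-5-hydroxyhex-2-ynoate
Product: 5 (6S)-6-(chloromethyl)-4-methyl-5,6-dihydro-2H-pyran-2-one, via hydroxy enoate 4 (not isolated)
Conditions: MeLi (5 equiv), CuI (2.5 equiv), THF, −78 °C; MeOH, −78 °C; aq NH4Cl; then TsOH (cat.), CH2Cl2, rt
Reagents that add atoms: lithium dimethylcuprate, [Li+].C[Cu-]C
Why: Syn carbocupration (conjugate addition) of the ynoate places the new methyl cis to H, so the carbinol chain is cis to the ester (Z), and acid-catalysed lactonisation locks this geometry in the six-membered ring; the carbinol centre is untouched.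

Step 3
Reactants: 5 (6S)-6-(chloromethyl)-4-methyl-5,6-dihydro-2H-pyran-2-one
Product: 6 (2Z,5S)-6-chloro-3-methylhex-2-ene-1,5-diol
Conditions: i-Bu2AlH (3.5 equiv), CH2Cl2, −78 → 0 °C; aq KNaC4H4O6
Reagents that add atoms: none
Why: Hydride 1,2-reduction of the unsaturated lactone (through the lactol) gives the allylic alcohol and frees the C5' hydroxyl without touching the Z olefin, the chloride or the stereocentre.

Step 4
Reactants: 6 (2Z,5S)-6-chloro-3-methylhex-2-ene-1,5-diol; 7 umbelliferone (7-hydroxy-2H-chromen-2-one)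
Product: 8 7-{[(2Z,5S)-6-chloro-5-hydroxy-3-methylhex-2-en-1-yl]oxy}-2H-chromen-2-one
Conditions: PPh3 (1.05 equiv), DIAD (1.05 equiv), THF, 0 °C → rt
Reagents that add atoms: none
Why: Mitsunobu etherification: the acidic phenol (pKa about 7.8) displaces the primary allylic oxyphosphonium by SN2 much faster than the hindered secondary chlorohydrin alcohol reacts, so the Z olefin and C5' are unchanged.

Step 5
Reactants: 8 7-{[(2Z,5S)-6-chloro-5-hydroxy-3-methylhex-2-en-1-yl]oxy}-2H-chromen-2-one
Product: 10 7-({(2S,3R)-3-methyl-3-[(2S)-oxiran-2-ylmethyl]oxiran-2-yl}methoxy)-2H-chromen-2-one, via epoxy chlorohydrin 9 (not isolated)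
Conditions: VO(acac)2 (5 mol %), t-BuOOH (1.2 equiv, decane), CH2Cl2, 0 °C → rt; then K2CO3, MeOH, 0 °C → rt, same flask
Reagents that add atoms: tert-butyl hydroperoxide, CC(C)(C)OO
Why: Homoallylic-hydroxyl-directed epoxidation (Mihelich-type) through a chair vanadate ester with CH2Cl and the olefinic CH(CH2OAr) carbon both equatorial (the axial alternative drives the cis CH2OAr group into the ring) delivers oxygen 1,3-syn to the C5' hydroxyl, giving the (2'S,3'R) oxirane with the Z geometry retained, and the same C5' alkoxide then displaces chloride (intramolecular Williamson) to close the second oxirane.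

Step 6
Reactants: 11 (S)-lactic acid; 12 pivalaldehyde
Product: 13 (2S,5S)-2-tert-butyl-5-methyl-1,3-dioxolan-4-one
Conditions: TsOH (cat.), H2SO4 (cat.), pentane, reflux (Dean–Stark); crystallisation from Et2O/pentane, −78 °C
Reagents that add atoms: none
Why: Acid-catalysed acetalisation with azeotropic water removal favours the cis (2S,5S) dioxolanone (about 4:1), which is freed from the trans isomer by low-temperature crystallisation, the lactate centre fixing the new acetal centre (Seebach acetal).

Step 7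
Reactants: 13 (2S,5S)-2-tert-butyl-5-methyl-1,3-dioxolan-4-one; 10 7-({(2S,3R)-3-methyl-3-[(2S)-oxiran-2-ylmethyl]oxiran-2-yl}methoxy)-2H-chromen-2-one
Product: 15 7-({(2S,3R)-3-{[(2R,4R)-4-hydroxy-4-methyl-5-oxooxolan-2-yl]methyl}-3-methyloxiran-2-yl}methoxy)-2H-chromen-2-one, via lithium alkoxide 14 (not isolated)
Conditions: 13 (2.5 equiv), LiN(i-Pr)2, THF, −78 °C; then 10, DMPU, −78 → −25 °C; aq NH4Cl
Reagents that add atoms: none
Why: The Seebach enolate opens the monosubstituted oxirane at CH2 by SN2 anti to the tert-butyl group (self-regeneration of stereocentres, net retention at the lactate carbon, giving C7' as in the target), and the C5' alkoxide, whose C–O bond is never broken, then attacks the acetal ester to close the γ-lactone with loss of pivalaldehyde (enolate–epoxide lactone annulation), the trisubstituted oxirane being too hindered to react.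

## Compound list

1 | ethyl propiolate (ethyl prop-2-ynoate) | C#CC(=O)OCC | starting material
2 | (S)-epichlorohydrin, (2S)-2-(chloromethyl)oxirane | ClC[C@@H]1CO1 | starting material
3 | ethyl (5S)-6-chloro-5-hydroxyhex-2-ynoate | CCOC(=O)C#CC[C@H](O)CCl | intermediate
4 | ethyl (2Z,5S)-6-chloro-5-hydroxy-3-methylhex-2-enoate | CCOC(=O)/C=C(/C)C[C@H](O)CCl | intermediate (not isolated)
5 | (6S)-6-(chloromethyl)-4-methyl-5,6-dihydro-2H-pyran-2-one | CC1=CC(=O)O[C@H](CCl)C1 | intermediate
6 | (2Z,5S)-6-chloro-3-methylhex-2-ene-1,5-diol | C/C(=C/CO)C[C@H](O)CCl | intermediate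
7 | umbelliferone (7-hydroxy-2H-chromen-2-one) | Oc1ccc2ccc(=O)oc2c1 | starting material
8 | 7-{[(2Z,5S)-6-chloro-5-hydroxy-3-methylhex-2-en-1-yl]oxy}-2H-chromen-2-one | C/C(=C/COc1ccc2ccc(=O)oc2c1)C[C@H](O)CCl | intermediate
9 | 7-({(2S,3R)-3-[(2S)-3-chloro-2-hydroxypropyl]-3-methyloxiran-2-yl}methoxy)-2H-chromen-2-one | C[C@]1(C[C@H](O)CCl)O[C@H]1COc1ccc2ccc(=O)oc2c1 | intermediate (not isolated)
10 | 7-({(2S,3R)-3-methyl-3-[(2S)-oxiran-2-ylmethyl]oxiran-2-yl}methoxy)-2H-chromen-2-one | C[C@]1(C[C@H]2CO2)O[C@H]1COc1ccc2ccc(=O)oc2c1 | intermediate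
11 | (S)-lactic acid | C[C@H](O)C(=O)O | starting material
12 | pivalaldehyde (2,2-dimethylpropanal) | CC(C)(C)C=O | starting material
13 | (2S,5S)-2-tert-butyl-5-methyl-1,3-dioxolan-4-one (cis) | C[C@@H]1O[C@@H](OC1=O)C(C)(C)C | intermediate
14 | lithium (2S)-1-[(2S,4R)-2-tert-butyl-4-methyl-5-oxo-1,3-dioxolan-4-yl]-3-[(2R,3S)-2-methyl-3-{[(2-oxo-2H-chromen-7-yl)oxy]methyl}oxiran-2-yl]propan-2-olate | C[C@]1(C[C@@H]([O-])C[C@@]2(C)O[C@H]2COc2ccc3ccc(=O)oc3c2)O[C@@H](OC1=O)C(C)(C)C.[Li+] | intermediate (not isolated)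
15 | 7-({(2S,3R)-3-{[(2R,4R)-4-hydroxy-4-methyl-5-oxooxolan-2-yl]methyl}-3-methyloxiran-2-yl}methoxy)-2H-chromen-2-one | C[C@]1(C[C@H]2C[C@@](C)(O)C(=O)O2)O[C@H]1COc1ccc2ccc(=O)oc2c1 | target

## Step count and risks

Total steps: 7. Longest linear sequence: 6 (steps 1, 2, 3, 4, 5, 7); step 6 is a one-step side branch.

Most likely to fail, in this order:

1. Step 7. Ester enolates open epoxides sluggishly without a Lewis acid, and a Lewis acid strong enough to help would rearrange the trisubstituted oxirane. The enolate of 13 also decomposes above about −30 °C, and the coumarin is a possible Michael acceptor. The fallback sets out from 10 and comes back at 15. LiI/AcOH in THF at −20 °C opens only the monosubstituted oxirane at CH2 to give the iodohydrin F1. Et3SiCl/imidazole gives the triethylsilyl ether F2. The lithium enolate of 13 is then alkylated by this primary iodide (LiN(i-Pr)2, THF/DMPU, −78 → −30 °C) to give the alkylated dioxolanone F3. Bu4NF removes silicon, and the freed C5' alkoxide closes the lactone with loss of pivalaldehyde to give 15.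

2. Step 5. The 1,3-syn selectivity rests on the chair vanadate model and the axial C3' methyl may erode it; the electron-poor allylic-ether olefin may also react slowly. The fallback sets out from 8 and comes back at 10. Boc2O/DMAP gives the tert-butyl carbonate F4. IBr in toluene at −85 °C (Bartlett–Smith iodocarbonate cyclisation) gives the cyclic iodocarbonate F5 with the 4,6-cis (1,3-syn) arrangement. K2CO3/MeOH then cleaves the carbonate, and the two alkoxides displace iodide (inversion at C2') and chloride, so both oxiranes of 10 again form in one operation.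

3. Step 2. With the free hydroxyl, the alkenylcuprate can equilibrate through the allenoate (Z/E erosion), add a second methyl, or the chlorohydrin alkoxide can close. The fallback sets out from 2 and comes back at 5. CH2=C(CH3)MgBr with CuI (10 mol %) in THF at −40 °C opens the epoxide at CH2 to give the chlorohydrin F6. Acryloyl chloride/Et3N gives the acrylate F7. Ring-closing metathesis with the second-generation Grubbs catalyst, RuCl2(=CHPh)(PCy3)(SIMes), in CH2Cl2 at 40 °C gives 5, the ring enforcing the Z olefin.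

## Further compounds

F1 | step 7 | 7-({(2S,3R)-3-[(2S)-2-hydroxy-3-iodopropyl]-3-methyloxiran-2-yl}methoxy)-2H-chromen-2-one | C[C@]1(C[C@H](O)CI)O[C@H]1COc1ccc2ccc(=O)oc2c1
F2 | step 7 | 7-({(2S,3R)-3-[(2S)-3-iodo-2-(triethylsilyloxy)propyl]-3-methyloxiran-2-yl}methoxy)-2H-chromen-2-one | C[C@]1(C[C@H](O[Si](CC)(CC)CC)CI)O[C@H]1COc1ccc2ccc(=O)oc2c1
F3 | step 7 | (2S,5R)-2-tert-butyl-5-methyl-5-[(2S)-3-[(2R,3S)-2-methyl-3-{[(2-oxo-2H-chromen-7-yl)oxy]methyl}oxiran-2-yl]-2-(triethylsilyloxy)propyl]-1,3-dioxolan-4-one | C[C@]1(C[C@@H](O[Si](CC)(CC)CC)C[C@@]2(C)O[C@H]2COc2ccc3ccc(=O)oc3c2)O[C@@H](OC1=O)C(C)(C)C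
F4 | step 5 | tert-butyl (2S,4Z)-1-chloro-4-methyl-6-[(2-oxo-2H-chromen-7-yl)oxy]hex-4-en-2-yl carbonate | C/C(=C/COc1ccc2ccc(=O)oc2c1)C[C@H](OC(=O)OC(C)(C)C)CCl
F5 | step 5 | 7-{(2R)-2-[(4R,6S)-6-(chloromethyl)-4-methyl-2-oxo-1,3-dioxan-4-yl]-2-iodoethoxy}-2H-chromen-2-one | C[C@@]1(C[C@@H](CCl)OC(=O)O1)[C@H](I)COc1ccc2ccc(=O)oc2c1
F6 | step 2 | (2S)-1-chloro-4-methylpent-4-en-2-ol | C=C(C)C[C@H](O)CCl
F7 | step 2 | (2S)-1-chloro-4-methylpent-4-en-2-yl prop-2-enoate | C=CC(=O)O[C@H](CCl)CC(C)=C
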